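I start with the easy step: I divide the target on the plateau by the catalyst charged.

all flasks: substrate 0.030 M; temperature 60 °C

|  | reagent | free catalyst | remark | time |
|---|---|---|---|---|
| delta | 1.3 equiv | 9.3 mol% | the very flask that is asked about, followed so far |  |
| epsilon | 1.3 equiv | 4.7 mol% | run made earlier |  |
| flask | 1.30 equiv | 9.3 mol% |  | 5.0 min |

- delta (time / min: target / %): 0.333: 14.7; 1.00: 25.1; 2.00: 28.6; 3.00: 29.1; 4.00: 28.2
- epsilon (time / min: target / %): 1.00: 13.4; 2.00: 14.2; 3.00: 15.7; 4.00: 15.9; 5.00: 14.9

(scatter of a reading: 0.5 percentage points)

- north: at 5.0 min raise the temperature by 20 K, then wait 10 min
- south: change nothing and wait 10 min more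
- south-east: at 5.0 min add free catalyst, 50.0 % of the amount charged, then wait 10 min
- west: at 5.0 min take out 90 % of the target then present, then wait 10 min
- north-east: at 5.0 min add reagent, 100 % of the amount charged, then wait 10 min

- target, in percent of the substrate first charged, at 5.0 min
- what to do for the largest gain in target; "none" if nothing gains more than 2 percentage points (north / south / south-east / west / north-east / none)
- target present, with what was taken out counted in, in percent of the substrate first charged, after north
- target present, with what was taken out counted in, in percent of the substrate first charged, after north-east

- target that was removed still counts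
- additions bring no volume worth counting
- the earlier runs do not show what temperature does; that part of a forecast is a guess

The delta readings from 2.00 min on average 28.6 % of the substrate charged, and with 9.3 mol% of catalyst that gives 3.08. I call this ratio of plateau target to catalyst charged the count, the turnover number. The epsilon readings from 2.00 min on give 3.23 from a different loading. So my bench rule, with substrate, reagent and temperature held as in these two runs, is that the plateau equals the count times the loading.

Now I join the two ends of the delta curve. At the early end, the first reading stands at about half of the plateau after 0.333 min. The late end is the plateau itself, and 5.0 min is far longer than that half-time, so I put the flask at 28.6 % now.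

The border I can reckon for the rule is where the count meets the room in the charge. At one of each per turnover, the substrate allows 10.8 turnovers per catalyst and the reagent 14.0, and the count stays below both. Extra reagent therefore adds nothing by my reckoning, and neither does waiting or taking target out. What heating does is a guess; I keep 28.6 % for north, and for north-east too. With both portions of catalyst counted against the whole substrate charge, the room is 7.17 turnovers per catalyst, above the count, so I choose south-east, with a gain of 14 percentage points to 42.6 %.

The forecast gives 28.8 % at 5.0 min, slightly above mine, chooses south-east, and puts north at 29 % and north-east at 29 %, on the ground that “The catalyst has died or been poisoned.”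

The flask gives 29.0 % at 5.0 min, its best choice is south-east, and north and north-east end at 29.0 % and 29.0 %.

    reagent + free catalyst ⇌ catalyst intermediate A (K = 918 /M, k = 25.5 /M/s, Ea = 44.0 kJ/mol, ΔH = −5.00 kJ/mol)
    substrate + catalyst intermediate A ⇌ catalyst intermediate B (K = 1270 /M, k = 303 /M/s, Ea = 37.0 kJ/mol, ΔH = −50.0 kJ/mol)
    catalyst intermediate B ⇌ catalyst intermediate C (K = 1.20, k = 0.237 /s, Ea = 82.0 kJ/mol, ΔH = −18.0 kJ/mol)
    catalyst intermediate C → free catalyst + target (k = 0.756 /s, Ea = 91.0 kJ/mol)
    free catalyst + target → free catalyst + over-reaction product (k = 9.85 /M/s, Ea = 52.0 kJ/mol)
    catalyst intermediate B → spent catalyst (k = 0.0566 /s, Ea = 97.0 kJ/mol)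
    (constants at 60 °C)

For the added catalyst the count gave 14 points, and the flask gains 12 points. On the neighbour flask with 23 mol% of free catalyst, the substrate allows 4.35 turnovers per catalyst, still above the count, and the count times the loading gives 70.8 %. At 5.00 min that neighbour flask holds 55.7 % target and 20.2 % over-reaction product, together 75.9 %, with 1.18 % of its substrate left.

Readings and results stem from a simulated flask for an exercise; noise was put on by code.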